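## The problem

The target 20 is a diaryl ether of two fully differentiated benzene rings. Ring A is a methyl benzoate numbered C1 (ester carbon), C2 (3-methylbut-2-enyloxy, "prenyloxy"), C4 (methyl) and C6 (aryloxy). Ring B is numbered C1′ (ether oxygen), C2′ and C4′ (methoxy) and C6′ (hydroxymethyl). The hard bond is the ether link O–C6: three of its four ortho positions are substituted, the ring B phenol is electron-rich and doubly ortho-substituted, and C6 sits next to the ester, so copper- or palladium-mediated etherification is unattractive. The molecule has no stereocenter and no configurationally fixed axis, so nothing has to be controlled except regiochemistry on the two rings. Three groups limit the conditions: the prenyl aryl ether (acid cleavage, Claisen rearrangement on heating, ene reactivity), the benzylic alcohol ortho to the ether oxygen (ionization, oxidation), and the ester between two ortho oxygens. That ester cannot be made by acyl substitution on the hindered acid but is easily made by alkylating the carboxylate. The enabling feature is the contiguous triad C6 (O-aryl), C1 (carboxyl), C2 (O-alkyl) on ring A. C6 and C1 can be read as the two carbons of an aryne that take up an oxygen nucleophile and a one-carbon electrophile, and the alkoxy group on C2 decides which carbon takes which. With carbon dioxide as the electrophile the carboxyl carbon arrives at the correct oxidation level.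

## Retrosynthesis

**20 to 19 (O–Si bond).** The benzylic hydroxyl is unmasked last from its triisopropylsilyl ether 19. A free benzylic alcohol would be an extra nucleophile in the aryne step, and a ring B carbonyl in its place would capture the aryl anion intramolecularly. The forward reaction only has to cleave a primary silyl ether beside a hindered ester and a prenyl ether.

**19 to 18 (the C=C bond of the prenyl group).** The isopropylidene terminus is exchanged for a methylene, giving the allyl ether 18. A prenyl ether on an aryne can undergo an intramolecular ene reaction through its allylic methyl hydrogens, whereas the allyl ether has no suitably placed allylic hydrogen. The forward step is a cross-metathesis that installs the isopropylidene group; it costs one step and avoids any deprotection and realkylation.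

**18 to 17 (ester O–CH3 bond).** The methyl ester is traced to the acid 17. Isolating the acid allows acid–base extraction to separate it from neutral by-products of the coupling. The forward alkylation of the carboxylate is insensitive to the two ortho substituents.

**17 to 9, 13 and 14 (O–C6 and C1–carboxyl bonds).** Both bonds are cut at once, which leads to the aryne 16, the ring B aryloxide 15 (the potassium salt of phenol 13) and carbon dioxide 14. The aryne is released from the ortho-silylaryl triflate 9. Cutting only the ether bond would require a hindered metal-mediated etherification, and cutting only the carboxyl bond would require lithiation of a diaryl ether that has a second doubly activated C–H on ring B. The three-component cut is the only one that uses the substitution pattern of ring A to set both bonds. It divides the molecule into two fragments of similar size plus a gas. The forward reaction must add the aryloxide at the aryne carbon remote from the allyloxy group and then carboxylate the anion before it is protonated.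

**9 to 6 to 5 (S–O, C–Si and O–Si bonds).** The silyl triflate 9 comes from the ortho-bromophenol 5 through its trimethylsilyl ether 6. Bromine–lithium exchange gives aryllithium 7, O-to-C silyl migration gives phenoxide 8, and triflation follows. Halogen–metal exchange at very low temperature is preferred to deprotonative metalation because the allyl ether would not tolerate an alkyllithium–diamine base.

**5 to 4 to 3 to 1 (O–allyl, two O–CH3 and C–Br bonds).** Phenol 5 is the monoallyl ether of the symmetric bromoresorcinol 4. Direct electrophilic bromination of the parent diol would go to the positions flanking the methyl group, so the bromine is placed between the oxygens by directed lithiation of the dimethyl ether 1 (giving 3 through aryllithium 2), and the methyl ethers are then removed. Each step is regiochemically unambiguous; the only statistical step is the monoallylation of 4.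

**13 to 12 to 11 to 10 (O–Si bond, C–H of the alcohol, C–CHO bond).** The ring B phenol 13 is the silyl ether of salicyl alcohol 12, the reduction product of aldehyde 11, which arises by ortho-formylation of 10 at its only free ortho position. Three steps give a phenol whose ortho and para positions are all blocked, which is what O-selective arylation requires.

## Roads not taken

**Alternative 1:** Ring B is built by cycloaddition. The C1′–C6′ and C4′–C5′ bonds are cut, giving the (Z)-4-aryloxy-1,3-dimethoxy-1-(trimethylsilyloxy)butadiene A2, whose aryl group is the complete ring A, and methyl (E)-3-nitroacrylate A3. In the forward step the oxygen-substituted terminus of A2 bonds to the ester-bearing carbon of A3, as directed by the nitro group, and the adduct aromatizes by loss of the nitro group and one methoxy group to the phenol diester A1. The merits are that the ring B oxygenation pattern is fixed by diene polarity, that the ether oxygen is brought in by simple alkylation of a ring A phenol, and that this type of cycloaddition–aromatization is well established. The weak points are specific to this target: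
- A1 carries two methyl esters, and only the ring B ester may be reduced to the hydroxymethyl group.
- The C4′ phenol of A1 still has to be methylated.
- The prenyl ether must survive the thermal cycloaddition and the acidic elimination.
- A2, with four heteroatom substituents, is a long and sensitive linear construct.

Alternative 1 is better in the maturity of its key reaction. The chosen plan sets against it convergence, a hydroxymethyl carbon that is never at the ester oxidation level, and a much shorter sequence.

**Alternative 2:** Ring A is formed by recyclization of a pyranone. The C3–C4 bond of ring A is cut, giving the 3-acetyl-4-aryloxy-6-methylpyran-2-one A5. A5 would be made from dehydroacetic acid A6 by activating its 4-hydroxyl and adding phenol 13 by addition–elimination. In the forward step a magnesium alkoxide in its alcohol opens the lactone to the methyl ester, and the acetyl methyl condenses with the liberated methyl ketone to give the salicylate A4. O-Prenylation of A4 would give 19. The merits are considerable. The sequence is about eight steps against twelve, it needs no cryogenic organolithium chemistry, the ester and a free C2 hydroxyl appear together already distinguished from the aryloxy group, and the prenyl group is introduced by plain alkylation without a metathesis step. In step count and operational simplicity this road is better. Its weak points lie in the key step: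
- The aryloxy group of A5 sits on the β-carbon of a vinylogous ester and can be exchanged for methoxide by addition–elimination, which would irreversibly give the ring A methyl ether.
- The opened intermediate has two aldol modes, acetyl methyl onto the ketone or ketone methyl onto the acetyl carbonyl, and only the first gives the required 2,6-dioxygenated 4-methyl pattern.
- Deacetylation by retro-Claisen cleavage can compete.

The chosen plan sets against this a regiochemistry fixed by aryne polarization, with no competing condensation modes, and an ether bond formed irreversibly and never exposed to alkoxide.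

**Alternative 3:** Ring A is formed by cycloaddition of an ynol ether to a pyranone. The C4–C5 and C6–C1 bonds are cut, giving the aryl ethynyl ether A8 (from phenol 13) and methyl 6-methyl-4-(prenyloxy)-2-oxopyran-3-carboxylate A9. In the forward step the nucleophilic CH terminus of A8 bonds to C6 of A9, the oxygen-bearing carbon bonds to C3, and the bridged adduct loses its lactone bridge as carbon dioxide 14. The product is A7, which is the same compound as 19 and one step from 20. This is the most convergent plan and has the shortest endgame, one step after the key step against three. The weak points: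
- A9 has a donating 4-alkoxy group and a 6-methyl group, both of which lower its reactivity as an electron-poor diene, so heating would be needed.
- At that temperature the prenyl vinylogous ester can rearrange, and the electron-rich, hindered ynol ether A8 can hydrate or oligomerize.
- Making A8 requires strong-base elimination chemistry on a derivative of 13.

The chosen plan sets against the better convergence of Alternative 3 an ionic key step at or below room temperature, an allyl surrogate that removes the thermal liability of the prenyl group, and two coupling partners (9 and 13) that are stable, storable compounds.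

Key step: step 9

## Route

Remark: 3,5-dimethoxytoluene (the dimethyl ether of orcinol), 2,4-dimethoxyphenol and carbon dioxide are taken as purchased materials.

Step 1
Reactants: 1 3,5-dimethoxytoluene
Product: 3 2-bromo-1,3-dimethoxy-5-methylbenzene, via (2,6-dimethoxy-4-methylphenyl)lithium 2 (not isolated)
Conditions: n-BuLi, THF, 0 °C → rt; BrCH2CH2Br, −78 °C → rt
Reagents that add atoms: 1,2-dibromoethane, BrCCBr
Why: Directed ortho-metalation; the C–H between the two methoxy groups is the most acidic ring hydrogen and both oxygens coordinate lithium, so lithiation is regiospecific there, and the aryllithium takes bromine from 1,2-dibromoethane with loss of ethene.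

Step 2
Reactants: 3 2-bromo-1,3-dimethoxy-5-methylbenzene
Product: 4 2-bromo-5-methylbenzene-1,3-diol
Conditions: BBr3, CH2Cl2, −78 °C → rt; H2O
Reagents that add atoms: none
Why: Lewis-acid cleavage of aryl methyl ethers; BBr3 converts both methoxy groups to aryloxyboron bromides and bromomethane without touching the aryl bromide, and hydrolysis frees the resorcinol.

Step 3
Reactants: 4 2-bromo-5-methylbenzene-1,3-diol
Product: 5 3-(allyloxy)-2-bromo-5-methylphenol
Conditions: allyl bromide (1 equiv), 4 (1.5 equiv), K2CO3, acetone, reflux
Reagents that add atoms: allyl bromide, C=CCBr
Why: Williamson mono-O-alkylation of a symmetric diol; the diol is used in excess and should be recoverable by base extraction, and the diallyl ether is the only neutral by-product, so the step is statistical but robust.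

Step 4
Reactants: 5 3-(allyloxy)-2-bromo-5-methylphenol
Product: 6 [3-(allyloxy)-2-bromo-5-methylphenoxy]trimethylsilane
Conditions: (Me3Si)2NH, THF, 70 °C; evaporation
Reagents that add atoms: hexamethyldisilazane, C[Si](C)(C)N[Si](C)(C)C
Why: O-Silylation of the phenol with hexamethyldisilazane; ammonia is the only by-product, so the moisture-sensitive silyl ether can be used directly after removal of volatiles.

Step 5
Reactants: 6 [3-(allyloxy)-2-bromo-5-methylphenoxy]trimethylsilane
Product: 9 3-(allyloxy)-5-methyl-2-(trimethylsilyl)phenyl trifluoromethanesulfonate, via [2-(allyloxy)-4-methyl-6-(trimethylsilyloxy)phenyl]lithium 7 (not isolated), via lithium 3-(allyloxy)-5-methyl-2-(trimethylsilyl)phenoxide 8 (not isolated)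
Conditions: n-BuLi, THF, −100 °C; Tf2O, −100 °C → rt
Reagents that add atoms: trifluoromethanesulfonic anhydride, O=S(=O)(OS(=O)(=O)C(F)(F)F)C(F)(F)F
Why: Bromine–lithium exchange at −100 °C is faster than any attack on the allyl ether; the aryllithium undergoes 1,3 O-to-C silyl migration (retro-Brook rearrangement) driven by phenoxide formation, and the phenoxide is O-sulfonylated, which is the standard entry to ortho-silylaryl triflates from ortho-bromophenols.

Step 6
Reactants: 10 2,4-dimethoxyphenol
Product: 11 2-hydroxy-3,5-dimethoxybenzaldehyde
Conditions: MgCl2, Et3N, (CH2O)n, MeCN, reflux; dil. HCl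
Reagents that add atoms: paraformaldehyde (as formaldehyde), C=O
Why: Magnesium-mediated ortho-formylation of a phenol; the magnesium phenoxide delivers formaldehyde to the ortho carbon and a second formaldehyde oxidizes the benzylic alkoxide by hydride transfer, and C6 is the only free ortho position of 10.

Step 7
Reactants: 11 2-hydroxy-3,5-dimethoxybenzaldehyde
Product: 12 2-(hydroxymethyl)-4,6-dimethoxyphenol
Conditions: NaBH4, MeOH, 0 °C; sat. NH4Cl
Reagents that add atoms: none
Why: Borohydride reduction of an aryl aldehyde; the neutral work-up keeps the electron-rich salicyl alcohol from ionizing to an ortho-quinone methide.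

Step 8
Reactants: 12 2-(hydroxymethyl)-4,6-dimethoxyphenol
Product: 13 2,4-dimethoxy-6-{[(triisopropylsilyl)oxy]methyl}phenol
Conditions: i-Pr3SiCl, imidazole, CH2Cl2, 0 °C → rt
Reagents that add atoms: chlorotriisopropylsilane, CC(C)[Si](Cl)(C(C)C)C(C)C
Why: Chemoselective silylation; the bulky chlorosilane should react at the unhindered primary hydroxyl while the phenol, flanked by two ortho substituents and hydrogen-bonded to the neighboring methoxy oxygen, stays free, and the triisopropylsilyl group is chosen for its resistance to fluoride in the next step.

Step 9
Reactants: 13 2,4-dimethoxy-6-{[(triisopropylsilyl)oxy]methyl}phenol; 9 3-(allyloxy)-5-methyl-2-(trimethylsilyl)phenyl trifluoromethanesulfonate; 14 carbon dioxide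
Product: 17 2-(allyloxy)-6-[2,4-dimethoxy-6-{[(triisopropylsilyl)oxy]methyl}phenoxy]-4-methylbenzoic acid, via potassium 2,4-dimethoxy-6-{[(triisopropylsilyl)oxy]methyl}phenoxide 15 (not isolated), via 3-(allyloxy)-5-methylbenzyne 16 (not isolated)
Conditions: KH, THF, 0 °C; then CO2 (1 atm), 9, KF, 18-crown-6, THF, 0 °C → rt; cold dil. HCl to pH 3
Reagents that add atoms: none
Why: Proposed new method: fluoride attacks silicon of 9 and expels triflate to give aryne 16, whose triple bond joins the future C6 and C1 of ring A with the allyloxy group on C2; aryloxide 15 adds through oxygen to C6, the aryne carbon remote from the allyloxy group, because the inductively withdrawing C–O bond stabilizes the negative charge that develops on the adjacent carbon C1 and distorts the aryne so that C6 is the more electrophilic terminus; the C1 aryl anion, flanked by two oxygens, is then captured by CO2, and the potassium carboxylate is protonated on work-up to 17. The closest known reactions are the KF/18-crown-6 promoted coupling of arynes, amines and CO2 to anthranilic acids and the fluoride-promoted O-arylation of phenols by ortho-silylaryl triflates; using an aryloxide as the nucleophile in the carboxylative coupling is the untested part. No ring is closed and no stereocenter is created; the step forms the O–C6 ether bond and the C1–carboxyl bond. The selectivities needed are regiochemistry of addition, secured by the 3-alkoxy substituent of the aryne; O- rather than C-arylation, secured because both ortho positions and the para position of 15 are substituted; carboxylation rather than protonation, secured by forming 15 with KH so that no conjugate acid remains, by THF instead of a C–H acidic solvent, and by a CO2-saturated solution; and freedom from internal traps, secured by the silyl-protected benzylic alcohol and by the allyl ether, which unlike a prenyl ether offers no allylic hydrogen placed for an intramolecular ene reaction. Acid–base extraction should separate 17 from any neutral diaryl ether formed by protonation.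

Step 10
Reactants: 17 2-(allyloxy)-6-[2,4-dimethoxy-6-{[(triisopropylsilyl)oxy]methyl}phenoxy]-4-methylbenzoic acid
Product: 18 methyl 2-(allyloxy)-6-[2,4-dimethoxy-6-{[(triisopropylsilyl)oxy]methyl}phenoxy]-4-methylbenzoate
Conditions: MeI, K2CO3, DMF, rt
Reagents that add atoms: iodomethane, CI
Why: Carboxylate O-alkylation (SN2 on iodomethane) is indifferent to the two ortho substituents that would block acyl substitution, and the silyl, allyl and aryl ethers are inert to it.

Step 11
Reactants: 18 methyl 2-(allyloxy)-6-[2,4-dimethoxy-6-{[(triisopropylsilyl)oxy]methyl}phenoxy]-4-methylbenzoate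
Product: 19 methyl 2-[2,4-dimethoxy-6-{[(triisopropylsilyl)oxy]methyl}phenoxy]-4-methyl-6-[(3-methylbut-2-en-1-yl)oxy]benzoate
Conditions: 2-methyl-2-butene (excess), second-generation Grubbs catalyst RuCl2(=CHPh)(PCy3)(H2IMes) (5 mol %), 1,4-benzoquinone (10 mol %), CH2Cl2, 40 °C, sealed vessel
Reagents that add atoms: 2-methyl-2-butene, CC=C(C)C
Why: Olefin cross-metathesis of a terminal alkene with 2-methyl-2-butene in large excess transfers an isopropylidene group and releases propene, the established way to turn an allyl into a prenyl ether; the trisubstituted product does not react further, and benzoquinone suppresses ruthenium hydride isomerization of the allyl ether.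

Step 12
Reactants: 19 methyl 2-[2,4-dimethoxy-6-{[(triisopropylsilyl)oxy]methyl}phenoxy]-4-methyl-6-[(3-methylbut-2-en-1-yl)oxy]benzoate
Product: 20 methyl 2-[2-(hydroxymethyl)-4,6-dimethoxyphenoxy]-4-methyl-6-[(3-methylbut-2-en-1-yl)oxy]benzoate
Conditions: Bu4NF, AcOH, THF, 0 °C → rt
Reagents that add atoms: none
Why: Fluoride cleavage of the silicon–oxygen bond; acetic acid buffers the liberated alkoxide so that the methyl ester, itself shielded by two ortho substituents, and the prenyl ether are left alone.

## Compound list

1 | 3,5-dimethoxytoluene | COc1cc(C)cc(OC)c1 | starting material
2 | (2,6-dimethoxy-4-methylphenyl)lithium | [Li]c1c(OC)cc(C)cc1OC | intermediate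
3 | 2-bromo-1,3-dimethoxy-5-methylbenzene | COc1cc(C)cc(OC)c1Br | intermediate
4 | 2-bromo-5-methylbenzene-1,3-diol | Cc1cc(O)c(Br)c(O)c1 | intermediate
5 | 3-(allyloxy)-2-bromo-5-methylphenol | C=CCOc1cc(C)cc(O)c1Br | intermediate
6 | [3-(allyloxy)-2-bromo-5-methylphenoxy]trimethylsilane | C=CCOc1cc(C)cc(O[Si](C)(C)C)c1Br | intermediate
7 | [2-(allyloxy)-4-methyl-6-(trimethylsilyloxy)phenyl]lithium | [Li]c1c(OCC=C)cc(C)cc1O[Si](C)(C)C | intermediate
8 | lithium 3-(allyloxy)-5-methyl-2-(trimethylsilyl)phenoxide | [Li+].[O-]c1cc(C)cc(OCC=C)c1[Si](C)(C)C | intermediate
9 | 3-(allyloxy)-5-methyl-2-(trimethylsilyl)phenyl trifluoromethanesulfonate | C=CCOc1cc(C)cc(OS(=O)(=O)C(F)(F)F)c1[Si](C)(C)C | intermediate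
10 | 2,4-dimethoxyphenol | COc1ccc(O)c(OC)c1 | starting material
11 | 2-hydroxy-3,5-dimethoxybenzaldehyde | COc1cc(C=O)c(O)c(OC)c1 | intermediate
12 | 2-(hydroxymethyl)-4,6-dimethoxyphenol | COc1cc(CO)c(O)c(OC)c1 | intermediate
13 | 2,4-dimethoxy-6-{[(triisopropylsilyl)oxy]methyl}phenol | COc1cc(CO[Si](C(C)C)(C(C)C)C(C)C)c(O)c(OC)c1 | intermediate
14 | carbon dioxide | O=C=O | starting material
15 | potassium 2,4-dimethoxy-6-{[(triisopropylsilyl)oxy]methyl}phenoxide | [K+].[O-]c1c(CO[Si](C(C)C)(C(C)C)C(C)C)cc(OC)cc1OC | intermediate
16 | 3-(allyloxy)-5-methylbenzyne (1,2-didehydro-3-(allyloxy)-5-methylbenzene) | C=CCOC1=CC(C)=CC#C1 | intermediate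
17 | 2-(allyloxy)-6-[2,4-dimethoxy-6-{[(triisopropylsilyl)oxy]methyl}phenoxy]-4-methylbenzoic acid | OC(=O)c1c(OCC=C)cc(C)cc1Oc1c(CO[Si](C(C)C)(C(C)C)C(C)C)cc(OC)cc1OC | intermediate
18 | methyl 2-(allyloxy)-6-[2,4-dimethoxy-6-{[(triisopropylsilyl)oxy]methyl}phenoxy]-4-methylbenzoate | COC(=O)c1c(OCC=C)cc(C)cc1Oc1c(CO[Si](C(C)C)(C(C)C)C(C)C)cc(OC)cc1OC | intermediate
19 | methyl 2-[2,4-dimethoxy-6-{[(triisopropylsilyl)oxy]methyl}phenoxy]-4-methyl-6-[(3-methylbut-2-en-1-yl)oxy]benzoate | COC(=O)c1c(OCC=C(C)C)cc(C)cc1Oc1c(CO[Si](C(C)C)(C(C)C)C(C)C)cc(OC)cc1OC | intermediate
20 | methyl 2-[2-(hydroxymethyl)-4,6-dimethoxyphenoxy]-4-methyl-6-[(3-methylbut-2-en-1-yl)oxy]benzoate | COC(=O)c1c(OCC=C(C)C)cc(C)cc1Oc1c(CO)cc(OC)cc1OC | target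

## Step count and risk

Total step count: 12. Longest linear sequence: 9 steps (steps 1–5, then 9–12). The ring B branch (steps 6–8) joins at step 9.

**Step 9 (key step, proposed new method).** Four things may go wrong:
- Protonation of the C1 aryl anion by adventitious proton sources may outrun capture by CO2, so that only O-arylation occurs.
- CO2 may reversibly carbonate the aryloxide. This lowers the concentration of free nucleophile and opens a path in which the carbonate oxygen adds to the aryne and the acyl group then migrates to carbon.
- Surplus aryne may arylate the product carboxylate.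
- Fluoride may cleave the benzylic silyl ether.

The fallback uses known chemistry, with the ether bond made by nucleophilic aromatic substitution and the carboxyl by oxidation. It sets out from 13. Purchased 2,6-difluoro-4-methylbenzaldehyde F1 is treated with allyl alcohol and NaH in THF at 0 °C. One fluoride should be displaced selectively, because the alkoxy group introduced deactivates the ring, to give 2-(allyloxy)-6-fluoro-4-methylbenzaldehyde F2. The potassium salt of 13 (K2CO3, DMF, about 100 °C) then displaces the remaining fluoride, which is activated by the ortho formyl group, to give 2-(allyloxy)-6-[2,4-dimethoxy-6-{[(triisopropylsilyl)oxy]methyl}phenoxy]-4-methylbenzaldehyde F3. Pinnick oxidation (NaClO2, NaH2PO4, 2-methyl-2-butene, t-BuOH–H2O) should give the acid, and the route is rejoined at 17.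

**Step 5.** The alkyllithium may deprotonate or add to the allyl ether, the aryllithium may cyclize onto the allyl double bond, or the silyl migration may be incomplete before triflation. The fallback postpones the allyl group until all organolithium chemistry is done, and it also bypasses the statistical step 3. It sets out from 4. Silylation of both hydroxyls with hexamethyldisilazane gives 2-bromo-5-methyl-1,3-bis(trimethylsilyloxy)benzene F4. Bromine–lithium exchange, retro-Brook migration of one silyl group, triflation and a mildly acidic work-up that removes the remaining O-silyl group should give 3-hydroxy-5-methyl-2-(trimethylsilyl)phenyl trifluoromethanesulfonate F5. Mitsunobu etherification with allyl alcohol (PPh3, diisopropyl azodicarboxylate, THF, 0 °C) is near-neutral and should therefore not trigger base-induced aryne formation. It gives the silyl triflate, and the route is rejoined at 9.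

**Step 11.** Ruthenium hydride species may move the allyl double bond into conjugation with oxygen, or the exchange may stall after ethylidene transfer, leaving a crotyl ether. The fallback replaces metathesis by deprotection and alkylation. It sets out from 18. Allyl transfer to morpholine with Pd(PPh3)4 (zerovalent palladium) in THF at rt should give methyl 2-[2,4-dimethoxy-6-{[(triisopropylsilyl)oxy]methyl}phenoxy]-6-hydroxy-4-methylbenzoate F6, the same structure as A4. Alkylation with prenyl bromide and K2CO3 in DMF then gives the prenyl ether, and the route is rejoined at 19.

**Step 8.** Silylation may take place at the phenolic oxygen or at both hydroxyls, and the salicyl alcohol may ionize to an ortho-quinone methide during handling. The fallback uses exhaustive protection followed by selective release. It sets out from 12. Treatment with i-Pr3SiOTf and 2,6-lutidine in CH2Cl2 silylates both oxygens to give triisopropyl(2,4-dimethoxy-6-{[(triisopropylsilyl)oxy]methyl}phenoxy)silane F7. K2CO3 in methanol at rt should cleave only the aryl silyl ether, since a phenoxide is a far better leaving group from silicon than an alkoxide. The route is rejoined at 13.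

## Further compounds

F1 | step 9 | 2,6-difluoro-4-methylbenzaldehyde | Cc1cc(F)c(C=O)c(F)c1
F2 | step 9 | 2-(allyloxy)-6-fluoro-4-methylbenzaldehyde | C=CCOc1cc(C)cc(F)c1C=O
F3 | step 9 | 2-(allyloxy)-6-[2,4-dimethoxy-6-{[(triisopropylsilyl)oxy]methyl}phenoxy]-4-methylbenzaldehyde | O=Cc1c(OCC=C)cc(C)cc1Oc1c(CO[Si](C(C)C)(C(C)C)C(C)C)cc(OC)cc1OC
F4 | step 5 | 2-bromo-5-methyl-1,3-bis(trimethylsilyloxy)benzene | Cc1cc(O[Si](C)(C)C)c(Br)c(O[Si](C)(C)C)c1
F5 | step 5 | 3-hydroxy-5-methyl-2-(trimethylsilyl)phenyl trifluoromethanesulfonate | Cc1cc(O)c([Si](C)(C)C)c(OS(=O)(=O)C(F)(F)F)c1
F6 | step 11 | methyl 2-[2,4-dimethoxy-6-{[(triisopropylsilyl)oxy]methyl}phenoxy]-6-hydroxy-4-methylbenzoate | COC(=O)c1c(O)cc(C)cc1Oc1c(CO[Si](C(C)C)(C(C)C)C(C)C)cc(OC)cc1OC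
F7 | step 8 | triisopropyl(2,4-dimethoxy-6-{[(triisopropylsilyl)oxy]methyl}phenoxy)silane | COc1cc(CO[Si](C(C)C)(C(C)C)C(C)C)c(O[Si](C(C)C)(C(C)C)C(C)C)c(OC)c1
A1 | alternative 1 | methyl 2-[4-hydroxy-2-methoxy-6-(methoxycarbonyl)phenoxy]-4-methyl-6-[(3-methylbut-2-en-1-yl)oxy]benzoate | COC(=O)c1c(OCC=C(C)C)cc(C)cc1Oc1c(C(=O)OC)cc(O)cc1OC
A2 | alternative 1 | methyl 2-{[(1Z)-2,4-dimethoxy-4-(trimethylsilyloxy)buta-1,3-dien-1-yl]oxy}-4-methyl-6-[(3-methylbut-2-en-1-yl)oxy]benzoate | COC(O[Si](C)(C)C)=C/C(OC)=C/Oc1cc(C)cc(OCC=C(C)C)c1C(=O)OC
A3 | alternative 1 | methyl (E)-3-nitroacrylate | COC(=O)/C=C/[N+](=O)[O-]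
A4 | alternative 2 | methyl 2-[2,4-dimethoxy-6-{[(triisopropylsilyl)oxy]methyl}phenoxy]-6-hydroxy-4-methylbenzoate | COC(=O)c1c(O)cc(C)cc1Oc1c(CO[Si](C(C)C)(C(C)C)C(C)C)cc(OC)cc1OC
A5 | alternative 2 | 3-acetyl-4-[2,4-dimethoxy-6-{[(triisopropylsilyl)oxy]methyl}phenoxy]-6-methyl-2H-pyran-2-one | CC(=O)C1=C(Oc2c(CO[Si](C(C)C)(C(C)C)C(C)C)cc(OC)cc2OC)C=C(C)OC1=O
A6 | alternative 2 | dehydroacetic acid (3-acetyl-4-hydroxy-6-methyl-2H-pyran-2-one) | CC(=O)C1=C(O)C=C(C)OC1=O
A7 | alternative 3 | methyl 2-[2,4-dimethoxy-6-{[(triisopropylsilyl)oxy]methyl}phenoxy]-4-methyl-6-[(3-methylbut-2-en-1-yl)oxy]benzoate | COC(=O)c1c(OCC=C(C)C)cc(C)cc1Oc1c(CO[Si](C(C)C)(C(C)C)C(C)C)cc(OC)cc1OC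
A8 | alternative 3 | 1-(ethynyloxy)-2,4-dimethoxy-6-{[(triisopropylsilyl)oxy]methyl}benzene | C#COc1c(CO[Si](C(C)C)(C(C)C)C(C)C)cc(OC)cc1OC
A9 | alternative 3 | methyl 6-methyl-4-[(3-methylbut-2-en-1-yl)oxy]-2-oxo-2H-pyran-3-carboxylate | COC(=O)C1=C(OCC=C(C)C)C=C(C)OC1=O
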